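## Retrosynthetic overview

1. Feature: ring A (cyclopentane C1–C5) and ring B (cycloheptane C1, C5–C10) share the C1–C5 bond, and the methyl on C1 is cis to the hydroxyl on C5. Once that oxygen is allylic to a C1=C2 double bond in ring A, it can deliver the methyl carbon to C1 as the CH2 of a cyclopropane (other sites: C4 CH–iPr, C8 C(CH3)OH, C9 CH–O-anisoyl).
2. Late stage: 29 ⇒ acylation of O9 of triol 27 ⇒ hydrogenolysis of the C2–CH2 bond of cyclopropane triol 26 ⇒ anti hydrolysis of β-epoxide 25 ⇒ C5-hydroxyl-directed epoxidation of C8=C9 in 24.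
3. Key disconnection: C1–CH2 and C2–CH2 of 24 ⇒ bicyclic dienol 21 (C1=C2, C8=C9, no carbon substituent on C1) + CH2I2, by hydroxyl-directed Simmons–Smith cyclopropanation.
4. Early stage: 21 ⇒ ring-closing metathesis (C8=C9) of trienol 20 ⇒ Grignard addition (C5–C6) to 2-allyl-5-isopropylcyclopentenone 17 ⇒ iodination and Stille allylation (C1–C10) ⇒ ring-closing metathesis of a vinyl ketone ⇒ Evans allylation (C4).
5. Ring order: ring A (step 6), ring B (step 10), cyclopropane (step 11, opened again in step 14), epoxide (step 12, opened in step 13).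

Key step: step 11

Conventions: the locants C1–C10 defined above are used for all bicyclic compounds; β is the face that carries the C5 hydroxyl, α the opposite face.
Remark on the chemistry: a metal alkoxide or carboxylate in which a product sits before aqueous work-up is not counted as a separate compound.

## Route

Step 1
Reactants: 1 (4R)-4-benzyl-1,3-oxazolidin-2-one; 2 3-methylbutanoyl chloride (isovaleryl chloride)
Product: 3 (4R)-4-benzyl-3-(3-methylbutanoyl)-1,3-oxazolidin-2-one
Conditions: Et3N, DMAP (cat.), CH2Cl2, 0 °C to rt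
Reagents that add atoms: 2 isovaleryl chloride, CC(C)CC(Cl)=O
Why: DMAP-catalysed N-acylation of the oxazolidinone by the acid chloride (acyl transfer through the acylpyridinium ion) should give the imide without touching the auxiliary stereocenter.

Step 2
Reactants: 3 (4R)-4-benzyl-3-(3-methylbutanoyl)-1,3-oxazolidin-2-one; 4 allyl bromide
Product: 6 (4R)-4-benzyl-3-[(2R)-2-(propan-2-yl)pent-4-enoyl]-1,3-oxazolidin-2-one, via sodium Z-enolate 5 (not isolated)
Conditions: NaN(SiMe3)2, THF, −78 °C; then allyl bromide, −78 to −40 °C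
Reagents that add atoms: 4 allyl bromide, C=CCBr
Why: Evans asymmetric alkylation: the chelated Z-enolate should be allylated on the face away from the benzyl group, which with the (R)-auxiliary sets the isopropyl-bearing carbon (the later C4) as R.

Step 3
Reactants: 6 (4R)-4-benzyl-3-[(2R)-2-(propan-2-yl)pent-4-enoyl]-1,3-oxazolidin-2-one
Product: 8 (2R)-2-(propan-2-yl)pent-4-enoic acid, via lithium peroxycarboxylate 7 (not isolated)
Conditions: LiOH, H2O2, THF/H2O (3:1), 0 °C; then Na2SO3 (aq.); then HCl (aq.) to pH 2
Reagents that add atoms: hydrogen peroxide, OO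
Why: Hydroperoxide cleavage of the imide: the hydroperoxide anion attacks the exocyclic carbonyl even of this alpha-branched imide, sulfite reduces the peracid salt to the carboxylate, and the alpha stereocenter should not be enolised at 0 °C.

Step 4
Reactants: 8 (2R)-2-(propan-2-yl)pent-4-enoic acid
Product: 10 (2R)-N-methoxy-N-methyl-2-(propan-2-yl)pent-4-enamide, via acyl imidazole 9 (not isolated)
Conditions: 1,1'-carbonyldiimidazole, CH2Cl2, rt; then MeNH(OMe)·HCl, rt
Reagents that add atoms: N,O-dimethylhydroxylamine hydrochloride, CNOC.Cl; 1,1'-carbonyldiimidazole, O=C(n1ccnc1)n1ccnc1 (its imidazolyl group is present in 9 only)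
Why: Weinreb amide formation through the acyl imidazole is a mild amide coupling without strong base, so the alpha stereocenter, which carries only alkyl groups, should be kept.

Step 5
Reactants: 10 (2R)-N-methoxy-N-methyl-2-(propan-2-yl)pent-4-enamide; 11 vinylmagnesium bromide
Product: 13 (4R)-4-(propan-2-yl)hepta-1,6-dien-3-one, via bromomagnesium hemiaminal 12 (not isolated)
Conditions: CH2=CHMgBr, THF, −78 to 0 °C; inverse quench into cold 1 M HCl (aq.)
Reagents that add atoms: 11 vinylmagnesium bromide, C=C[Mg]Br
Why: Weinreb ketone synthesis: the chelated adduct should resist a second addition and collapse only on the acidic quench, which also keeps the released amine protonated so that it cannot add to the vinyl ketone.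

Step 6
Reactants: 13 (4R)-4-(propan-2-yl)hepta-1,6-dien-3-one
Product: 14 (5R)-5-(propan-2-yl)cyclopent-2-en-1-one
Conditions: second-generation Grubbs catalyst RuCl2(=CHPh)(H2IMes)(PCy3) (2 mol %), CH2Cl2, 40 °C
Reagents that add atoms: none
Why: Ring-closing metathesis of the vinyl ketone with the terminal alkene should close ring A with loss of ethylene under neutral conditions that leave the alpha stereocenter alone.

Step 7
Reactants: 14 (5R)-5-(propan-2-yl)cyclopent-2-en-1-one
Product: 15 (5R)-2-iodo-5-(propan-2-yl)cyclopent-2-en-1-one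
Conditions: I2, pyridine, CH2Cl2, 0 °C to rt
Reagents that add atoms: iodine, II
Why: Johnson alpha-iodination of an enone (conjugate addition of pyridine, iodination of the enolate, elimination) should put iodine on the alpha carbon, the later C1, under weakly basic conditions that should not epimerise the hindered alpha' center.

Step 8
Reactants: 15 (5R)-2-iodo-5-(propan-2-yl)cyclopent-2-en-1-one; 16 allyltributylstannane
Product: 17 (5R)-5-(propan-2-yl)-2-(prop-2-en-1-yl)cyclopent-2-en-1-one
Conditions: Pd2(dba)3 (2.5 mol %), AsPh3, CuI, N-methylpyrrolidone, rt to 50 °C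
Reagents that add atoms: 16 allyltributylstannane, C=CC[Sn](CCCC)(CCCC)CCCC
Why: Stille coupling of the alpha-iodoenone (oxidative addition to zerovalent palladium, allyl transfer from tin helped by AsPh3 and CuI, reductive elimination) should form the C1–C10 bond in a neutral medium that spares the skipped diene and the C4 stereocenter.

Step 9
Reactants: 17 (5R)-5-(propan-2-yl)-2-(prop-2-en-1-yl)cyclopent-2-en-1-one; 18 4-bromo-2-methylbut-1-ene
Product: 20 (1S,5R)-1-(3-methylbut-3-en-1-yl)-5-(propan-2-yl)-2-(prop-2-en-1-yl)cyclopent-2-en-1-ol, via homoallyl Grignard reagent 19 (not isolated)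
Conditions: 18, Mg, THF, rt; then 17 premixed with LaCl3·2LiCl (1 equiv), THF, −20 to 0 °C; NH4Cl (aq.)
Reagents that add atoms: 18 4-bromo-2-methylbut-1-ene, C=C(C)CCBr; magnesium, [Mg] (present in 19 only)
Why: Lanthanum-chloride-promoted Grignard 1,2-addition, which suppresses enolisation and conjugate addition, should attack the flat enone carbonyl on the face opposite the adjacent isopropyl group, so the new chain (C6) ends trans and the C5 hydroxyl cis to isopropyl.

Step 10
Reactants: 20 (1S,5R)-1-(3-methylbut-3-en-1-yl)-5-(propan-2-yl)-2-(prop-2-en-1-yl)cyclopent-2-en-1-ol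
Product: 21 (3R,3aS)-6-methyl-3-(propan-2-yl)-2,3,3a,4,5,8-hexahydroazulen-3a-ol (bicyclic dienol: C1=C2 and C8=C9, CH3 on C8, C5 OH β, C4 isopropyl β, no methyl on C1)
Conditions: second-generation Grubbs catalyst RuCl2(=CHPh)(H2IMes)(PCy3) (5 mol %), CH2Cl2 (0.005 M), 40 °C
Reagents that add atoms: none
Why: Ring-closing metathesis between the allyl terminus and the 1,1-disubstituted terminus should close the seven-membered ring B with the trisubstituted C8=C9 bond, while the endocyclic trisubstituted C1=C2 bond is inert and the free tertiary hydroxyl is tolerated.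

Step 11
Reactants: 21 bicyclic dienol; 22 diiodomethane
Product: 24 cyclopropane-fused alcohol (CH2 bridging C1 and C2 on the β face, C8=C9 kept, C5 OH β, C4 isopropyl β), via ethylzinc alkoxide 23 (not isolated)
Conditions: ZnEt2 (2.1 equiv), CH2Cl2, −20 °C; then CH2I2 (1.3 equiv), −20 to 0 °C; NH4Cl (aq.)
Reagents that add atoms: 22 diiodomethane, ICI; diethylzinc, CC[Zn]CC (present in 23 only)
Why: This is a hydroxyl-directed Simmons–Smith cyclopropanation in the Furukawa form, the closest known cases being the syn cyclopropanation of cyclopent-2-enols and of tertiary cyclic allylic alcohols. ZnEt2 first turns the C5 hydroxyl into ethylzinc alkoxide 23, and the carbenoid EtZnCH2I formed from the remaining ZnEt2 and CH2I2 binds to that oxygen. The bound carbenoid then passes CH2 to C1=C2 through a concerted butterfly transition state, a [2+1] closure that makes C1–CH2 and C2–CH2 together and fuses the three-membered ring cis onto ring A. Both new stereocenters, C1 and C2, are controlled by the C5 stereocenter, since the tethered carbenoid reaches only the β face, so the CH2 ends cis to the hydroxyl where the methyl is needed. The step needs face selectivity and site selectivity over the trisubstituted C8=C9 bond; both rest on the same coordination, because the alkoxide is allylic only to C1=C2 while C8=C9 lies four bonds away across ring B, and alkoxide-bound delivery is much faster than attack on an unbound alkene. Keeping the carbenoid near one equivalent at low temperature should hold that margin.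

Step 12
Reactants: 24 cyclopropane-fused alcohol
Product: 25 8β,9β-epoxide of 24 (epoxide oxygen cis to the C5 OH)
Conditions: VO(acac)2 (5 mol %), t-BuOOH (1.5 equiv, in decane), CH2Cl2, 0 °C to rt
Reagents that add atoms: tert-butyl hydroperoxide, CC(C)(C)OO
Why: Vanadium-catalysed hydroxyl-directed epoxidation: the tertiary C5 hydroxyl, bishomoallylic to C8=C9 by either arc of ring B, should bind the vanadium alkylperoxide and deliver oxygen to the β face, which sets C8 and C9, while the cyclopropane is inert.

Step 13
Reactants: 25 8β,9β-epoxide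
Product: 26 cyclopropane triol (C5 OH β, C8 OH α with C8 CH3 β, C9 OH β, CH2 bridge on C1/C2 β)
Conditions: HClO4 (0.1 M aq., cat.), THF/H2O (3:1), 0 °C
Reagents that add atoms: water, O
Why: Acid-catalysed epoxide hydrolysis: water should attack the protonated epoxide at the tertiary C8 from the α face with inversion, leaving the epoxide oxygen on C9 (β) and giving the trans 8α,9β-diol; the β-oriented C5 hydroxyl cannot reach the back side of C8, and at this acidity the epoxide should open well before the tertiary cyclopropylcarbinol ionises.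

Step 14
Reactants: 26 cyclopropane triol
Product: 27 (3R,3aS,6R,7R,8aR)-6,8a-dimethyl-3-(propan-2-yl)decahydroazulene-3a,6,7-triol
Conditions: H2 (3 atm), PtO2, AcOH, rt
Reagents that add atoms: none
Why: Catalytic hydrogenolysis of the cyclopropane, driven by strain release, should cleave the least substituted and least hindered C2–CH2 bond, so the CH2 stays on C1 as the methyl group with the C1 configuration unchanged; no other reducible group is present.

Step 15
Reactants: 27 triol; 28 4-methoxybenzoyl chloride
Product: 29 (3R,3aS,6R,7R,8aR)-3a,6-dihydroxy-6,8a-dimethyl-3-(propan-2-yl)decahydroazulen-7-yl 4-methoxybenzoate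
Conditions: 4-MeOC6H4COCl (1.2 equiv), pyridine, DMAP (cat.), CH2Cl2, 0 °C to rt
Reagents that add atoms: 28 4-methoxybenzoyl chloride, COc1ccc(C(Cl)=O)cc1
Why: DMAP-catalysed acylation should take place only at the secondary C9 hydroxyl, since the C5 and C8 hydroxyls are tertiary and hindered, and no stereocenter is affected.

## Compound list

1 | (4R)-4-benzyl-1,3-oxazolidin-2-one | O=C1N[C@H](Cc2ccccc2)CO1 | starting material
2 | 3-methylbutanoyl chloride (isovaleryl chloride) | CC(C)CC(Cl)=O | starting material
3 | (4R)-4-benzyl-3-(3-methylbutanoyl)-1,3-oxazolidin-2-one | CC(C)CC(=O)N1[C@H](Cc2ccccc2)COC1=O | intermediate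
4 | allyl bromide (3-bromoprop-1-ene) | C=CCBr | starting material
5 | sodium (Z)-enolate of 3 | CC(C)/C=C(\[O-])N1[C@H](Cc2ccccc2)COC1=O.[Na+] | intermediate
6 | (4R)-4-benzyl-3-[(2R)-2-(propan-2-yl)pent-4-enoyl]-1,3-oxazolidin-2-one | C=CC[C@H](C(C)C)C(=O)N1[C@H](Cc2ccccc2)COC1=O | intermediate
7 | lithium (2R)-2-(propan-2-yl)pent-4-eneperoxoate | C=CC[C@H](C(C)C)C(=O)O[O-].[Li+] | intermediate
8 | (2R)-2-(propan-2-yl)pent-4-enoic acid | C=CC[C@H](C(C)C)C(=O)O | intermediate
9 | 1-[(2R)-2-(propan-2-yl)pent-4-enoyl]imidazole | C=CC[C@H](C(C)C)C(=O)n1ccnc1 | intermediate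
10 | (2R)-N-methoxy-N-methyl-2-(propan-2-yl)pent-4-enamide | C=CC[C@H](C(C)C)C(=O)N(C)OC | intermediate
11 | vinylmagnesium bromide | C=C[Mg]Br | starting material
12 | bromomagnesium alkoxide of the tetrahedral adduct of 10 and 11 | C=CC[C@H](C(C)C)C(O[Mg]Br)(C=C)N(C)OC | intermediate
13 | (4R)-4-(propan-2-yl)hepta-1,6-dien-3-one | C=CC[C@H](C(C)C)C(=O)C=C | intermediate
14 | (5R)-5-(propan-2-yl)cyclopent-2-en-1-one | O=C1C=CC[C@@H]1C(C)C | intermediate
15 | (5R)-2-iodo-5-(propan-2-yl)cyclopent-2-en-1-one | O=C1C(I)=CC[C@@H]1C(C)C | intermediate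
16 | allyltributylstannane | C=CC[Sn](CCCC)(CCCC)CCCC | starting material
17 | (5R)-5-(propan-2-yl)-2-(prop-2-en-1-yl)cyclopent-2-en-1-one | O=C1C(CC=C)=CC[C@@H]1C(C)C | intermediate
18 | 4-bromo-2-methylbut-1-ene | C=C(C)CCBr | starting material
19 | (3-methylbut-3-en-1-yl)magnesium bromide | C=C(C)CC[Mg]Br | intermediate
20 | (1S,5R)-1-(3-methylbut-3-en-1-yl)-5-(propan-2-yl)-2-(prop-2-en-1-yl)cyclopent-2-en-1-ol | C=CCC1=CC[C@H](C(C)C)[C@@]1(O)CCC(C)=C | intermediate
21 | (3R,3aS)-6-methyl-3-(propan-2-yl)-2,3,3a,4,5,8-hexahydroazulen-3a-ol (bicyclic dienol, C1=C2 and C8=C9) | CC1=CCC2=CC[C@H](C(C)C)[C@@]2(O)CC1 | intermediate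
22 | diiodomethane | ICI | starting material
23 | ethylzinc alkoxide of 21 | CC1=CCC2=CC[C@H](C(C)C)[C@@]2(O[Zn]CC)CC1 | intermediate
24 | cyclopropane-fused alcohol: CH2 bridging C1 and C2 on the β face, C8=C9, C5 OH β, C4 isopropyl β | CC1=CC[C@@]2(C3)[C@H]3C[C@H](C(C)C)[C@@]2(O)CC1 | intermediate
25 | 8β,9β-epoxide of 24 | O1[C@@H]2C[C@@]3(C4)[C@H]4C[C@H](C(C)C)[C@@]3(O)CC[C@]12C | intermediate
26 | cyclopropane triol: C5 OH β, C8 OH α, C9 OH β, CH2 bridge on C1/C2 β | O[C@@H]1C[C@@]2(C3)[C@H]3C[C@H](C(C)C)[C@@]2(O)CC[C@@]1(C)O | intermediate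
27 | (3R,3aS,6R,7R,8aR)-6,8a-dimethyl-3-(propan-2-yl)decahydroazulene-3a,6,7-triol | O[C@@H]1C[C@@]2(C)CC[C@H](C(C)C)[C@@]2(O)CC[C@@]1(C)O | intermediate
28 | 4-methoxybenzoyl chloride | COc1ccc(C(Cl)=O)cc1 | starting material
29 | (3R,3aS,6R,7R,8aR)-3a,6-dihydroxy-6,8a-dimethyl-3-(propan-2-yl)decahydroazulen-7-yl 4-methoxybenzoate | COc1ccc(C(=O)O[C@@H]2C[C@@]3(C)CC[C@H](C(C)C)[C@@]3(O)CC[C@@]2(C)O)cc1 | target

## Step count and risks

Total step count: 15. Longest linear sequence: 15 steps (1 and 2 to 29).

**Step 11.** Site selectivity may be lost: methylene may also be transferred to the electron-rich C8=C9 bond, or the hindered tertiary alkoxide may react slowly, so that an excess of carbenoid is needed and the margin disappears. The fallback sets out from enone 17 and runs the directed cyclopropanation before any side chain with a nucleophilic alkene is present.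
- Luche reduction (NaBH4, CeCl3·7H2O, MeOH, −78 °C), with hydride entering anti to the isopropyl group, should give (1S,5R)-5-(propan-2-yl)-2-(prop-2-en-1-yl)cyclopent-2-en-1-ol F1.
- ZnEt2/CH2I2 on this secondary cyclopentenol, whose only other alkene is a monosubstituted vinyl group, should give the syn cyclopropyl carbinol 3-(propan-2-yl)-1-(prop-2-en-1-yl)bicyclo[3.1.0]hexan-2-ol F2.
- Dess–Martin periodinane should oxidise it to 3-(propan-2-yl)-1-(prop-2-en-1-yl)bicyclo[3.1.0]hexan-2-one F3.
- Grignard reagent 19 with LaCl3·2LiCl should add from the α face, opposite both the isopropyl group and the cyclopropane CH2, to give 2-(3-methylbut-3-en-1-yl)-3-(propan-2-yl)-1-(prop-2-en-1-yl)bicyclo[3.1.0]hexan-2-ol F4.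
- Ring-closing metathesis with the second-generation Grubbs catalyst then closes ring B and the fallback comes back to the route at 24.

**Step 13.** The epoxide may open with carbocation character at C8, so that the β-oriented C5 hydroxyl closes a transannular ether or water enters with retention; water may attack C9 instead; or the mineral acid may ionise the tertiary cyclopropylcarbinol. The fallback sets out from epoxide 25 and brings in the C8 oxygen as acetate and not as water, without mineral acid. Buffered acetolysis (AcOH, NaOAc, rt to 40 °C) should open the epoxide at C8 with inversion to the 8α-acetoxy-5β,9β-diol F5. Methanolysis (K2CO3, MeOH, rt) should then remove the acetate, and the fallback comes back to the route at 26.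

**Step 14.** Hydrogenolysis may cleave the wrong cyclopropane bond (C1–CH2, which would leave the methyl on C2, or C1–C2, which would enlarge ring A), the cyclopropylcarbinol may rearrange in acetic acid, or the reaction may stall. The fallback leaves the cyclopropane out and brings in the C1 methyl by a silicon-tethered radical cyclisation from the same C5 oxygen (Stork reductive methylation). It sets out from dienol 21.
- ClSiMe2CH2Br, imidazole, DMF should give the (bromomethyl)dimethylsilyl ether of 21 F6.
- Bu3SnH (slow addition), AIBN, benzene, 80 °C should close a five-membered ring by 5-exo attack of the silylmethyl radical on C1 from the β face; the C2 radical takes hydrogen from the stannane, giving the cyclic siloxane (O5–SiMe2–CH2–C1) F7.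
- Bu4NF, DMF, 75 °C should cleave the C–Si bond and leave the methyl group in (3R,3aS,8aR)-6,8a-dimethyl-3-(propan-2-yl)-2,3,4,5,8,8a-hexahydro-1H-azulen-3a-ol F8.
- VO(acac)2/t-BuOOH as in step 12 should give the 8β,9β-epoxide of F8 F9, and aqueous HClO4 as in step 13, now without a cyclopropylcarbinol, should give triol 27, where the fallback comes back to the route.

Further compounds
F1 | step 11 | (1S,5R)-5-(propan-2-yl)-2-(prop-2-en-1-yl)cyclopent-2-en-1-ol | C=CCC1=CC[C@H](C(C)C)[C@@H]1O
F2 | step 11 | 3-(propan-2-yl)-1-(prop-2-en-1-yl)bicyclo[3.1.0]hexan-2-ol (OH, isopropyl and cyclopropane CH2 on the same face) | C=CC[C@@]1(C2)[C@H]2C[C@H](C(C)C)[C@@H]1O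
F3 | step 11 | 3-(propan-2-yl)-1-(prop-2-en-1-yl)bicyclo[3.1.0]hexan-2-one | C=CC[C@@]1(C2)[C@H]2C[C@H](C(C)C)C1=O
F4 | step 11 | 2-(3-methylbut-3-en-1-yl)-3-(propan-2-yl)-1-(prop-2-en-1-yl)bicyclo[3.1.0]hexan-2-ol | C=CC[C@@]1(C2)[C@H]2C[C@H](C(C)C)[C@@]1(O)CCC(C)=C
F5 | step 13 | 8α-acetoxy-5β,9β-diol (8-O-acetate of 26) | O[C@@H]1C[C@@]2(C3)[C@H]3C[C@H](C(C)C)[C@@]2(O)CC[C@@]1(C)OC(C)=O
F6 | step 14 | (bromomethyl)dimethylsilyl ether of 21 | CC1=CCC2=CC[C@H](C(C)C)[C@@]2(O[Si](C)(C)CBr)CC1
F7 | step 14 | cyclic siloxane (O5–SiMe2–CH2–C1) | CC1=CC[C@@]2(C[Si](C)(C)O3)CC[C@H](C(C)C)[C@@]23CC1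
F8 | step 14 | (3R,3aS,8aR)-6,8a-dimethyl-3-(propan-2-yl)-2,3,4,5,8,8a-hexahydro-1H-azulen-3a-ol | CC1=CC[C@@]2(C)CC[C@H](C(C)C)[C@@]2(O)CC1
F9 | step 14 | 8β,9β-epoxide of F8 | O1[C@@H]2C[C@@]3(C)CC[C@H](C(C)C)[C@@]3(O)CC[C@]12C
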